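Ring A is assembled across its spiro atom (spiro[5.5]undecane numbering: ring A C1–C5, spiro C6, ring B C7–C11). An exo-selective, catalytic asymmetric Diels–Alder reaction joins a ring B α-methylene ketone that already carries the C8 vinyl bromide to a (1E,3E)-4-bromo-3-methyl-1-siloxybutadiene, forging the C4–C5 (CHBr–CH2) and C1–C6 (CHO–spiro) bonds at once. The step exploits the 1,4-cis relationship of the C1 oxygen and the C4 bromine across ring A together with the quaternary spiro carbon C6, and fixes all three centres. The allylic bromine then relays its configuration to C3 in a bromonium-guided hydrochlorination; the ring B ketone becomes a bromodiene, and two epoxidations, the first directed by the C1 hydroxyl, complete the target.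

Key step: step 8

Remark: the enantiomer of the acid catalyst that delivers the 6R adduct is used in step 8.

Step 1
Reactants: 1 2,2-dimethylcyclohexane-1,3-dione
Product: 2 3-bromo-2,2-dimethylcyclohex-3-en-1-one
Conditions: (PhO)3P, Br2, CH2Cl2, −60 °C; then 1 (1 equiv), Et3N, −60 °C → reflux
Reagents that add atoms: bromine BrBr (delivered as triphenyl phosphite dibromide)
Why: Ketone-to-vinyl-bromide conversion through an enol phosphonium species with loss of triphenyl phosphate; one equivalent of reagent should limit the reaction to one carbonyl, and the quaternary C2 leaves only one direction for the new alkene.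

Step 2
Reactants: 2 3-bromo-2,2-dimethylcyclohex-3-en-1-one
Product: 3 1-bromo-6,6-dimethyl-5-methylidenecyclohex-1-ene
Conditions: Ph3PCH3Br, KOtBu, toluene, 0 → 80 °C
Reagents that add atoms: methyltriphenylphosphonium bromide C[P+](c1ccccc1)(c1ccccc1)c1ccccc1.[Br-]
Why: Wittig methylenation with the salt-free ylide at elevated temperature, the usual answer to a ketone flanked by a quaternary carbon; the vinyl bromide is inert to the ylide.

Step 3
Reactants: 3 1-bromo-6,6-dimethyl-5-methylidenecyclohex-1-ene
Product: 4 rac-4-bromo-5,5-dimethyl-6-methylidenecyclohex-3-en-1-ol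
Conditions: SeO2 (cat.), t-BuOOH, CH2Cl2, 0 °C → rt
Reagents that add atoms: tert-butyl hydroperoxide CC(C)(C)OO (terminal oxygen source), selenium dioxide O=[Se]=O (catalytic oxygen carrier)
Why: Riley-type allylic oxidation (ene reaction, then 2,3-sigmatropic shift) of the electron-richer 1,1-disubstituted alkene, whose only allylic C–H bonds are those of the ring CH2; the carbinol centre is racemic and is erased in step 4.

Step 4
Reactants: 4 rac-4-bromo-5,5-dimethyl-6-methylidenecyclohex-3-en-1-ol
Product: 5 4-bromo-5,5-dimethyl-6-methylidenecyclohex-3-en-1-one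
Conditions: MnO2, CH2Cl2, rt; filtered and used at once
Reagents that add atoms: none
Why: Selective oxidation of an allylic alcohol by MnO2 under neutral conditions; these should spare the dimerisation-prone α-methylene ketone, which the adjacent gem-dimethyl group also shields.

Step 5
Reactants: 6 but-3-yn-1-ol
Product: 8 (3E)-4-bromo-3-methylbut-3-en-1-ol, via alkenylalane 7 (not isolated)
Conditions: AlMe3, Cp2ZrCl2 (cat.), CH2Cl2, 0 °C → rt; then NBS, THF, −30 → 0 °C
Reagents that add atoms: trimethylaluminium C[Al](C)C, N-bromosuccinimide O=C1CCC(=O)N1Br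
Why: Negishi zirconium-catalysed carboalumination adds methyl and aluminium syn across the alkyne, and bromodealumination with retention gives the E-vinyl bromide (bromine trans to the chain).

Step 6
Reactants: 8 (3E)-4-bromo-3-methylbut-3-en-1-ol
Product: 9 (3E)-4-bromo-3-methylbut-3-enal
Conditions: Dess–Martin periodinane, pyridine, CH2Cl2, 0 °C; used crude
Reagents that add atoms: none
Why: Buffered Dess–Martin oxidation should give the β,γ-unsaturated aldehyde without moving the double bond into conjugation.

Step 7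
Reactants: 9 (3E)-4-bromo-3-methylbut-3-enal
Product: 10 {[(1E,3E)-4-bromo-3-methylbuta-1,3-dien-1-yl]oxy}tri(propan-2-yl)silane
Conditions: TIPSOTf, Et3N, Et2O, −78 → 0 °C
Reagents that add atoms: triisopropylsilyl trifluoromethanesulfonate CC(C)[Si](OS(=O)(=O)C(F)(F)F)(C(C)C)C(C)C
Why: Soft enolisation removes the doubly activated α-hydrogen and leaves the E-vinyl bromide untouched; the conjugated 1E dienol ether is the isomer needed, and any 1Z isomer formed alongside is carried on because it is inert in step 8.

Step 8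
Reactants: 5 4-bromo-5,5-dimethyl-6-methylidenecyclohex-3-en-1-one, 10 {[(1E,3E)-4-bromo-3-methylbuta-1,3-dien-1-yl]oxy}tri(propan-2-yl)silane (1.5 equiv)
Product: 11 (1S,4S,6R)-4,8-dibromo-3,7,7-trimethyl-1-{[tri(propan-2-yl)silyl]oxy}spiro[5.5]undeca-2,8-dien-11-one
Conditions: 1,1,1-trifluoro-N-[4-oxido-2,6-bis(2,4,6-triisopropylphenyl)dinaphtho[2,1-d:1′,2′-f][1,3,2]dioxaphosphepin-4-yl]methanesulfonamide (10 mol %, the enantiomer that gives 6R), 4 Å MS, toluene, −78 → −40 °C
Reagents that add atoms: none
Why: The strong chiral Brønsted acid (or its silylated form after silyl transfer from 10) activates the s-cis-locked enone carbonyl of 5, and the electron-rich diene adds in a concerted, asynchronous [4+2] mode in which its bromine-bearing terminus (future C4) bonds first to the exocyclic CH2 (C5) and the siloxy-bearing terminus (C1) then closes onto the α-carbon to create the spiro atom C6. The closest known reaction types are the catalytic asymmetric spirocyclising Diels–Alder reaction of α-methylene cycloalkanones and the N-triflyl phosphoramide-catalysed Diels–Alder reaction of enones with siloxydienes. Ring A is closed by intermolecular [4+2] cycloaddition, suprafacial on both partners, with the ortho regiochemistry dictated jointly by the 1-siloxy and 3-methyl donors. C1 and C4 emerge cis because both substituents are outside groups of the (1E,3E)-diene; their relation to C6 follows from the exo transition state (carbonyl exo, CMe2 carbon under the diene) that s-cis-locked α-methylene carbonyl dienophiles prefer and that the bulky acid on the carbonyl should reinforce; the absolute configuration at C6 is set by the chiral counter-anion pocket, which selects one enantiotopic face of the C6=CH2 bond. The step therefore needs regio-, exo- and enantioface selectivity, secured respectively by the donor pattern of the diene, the locked enone geometry plus catalyst bulk, and the catalyst. Any 1Z isomer of 10 cannot reach the s-cis conformation and stays behind, so only the 1E,3E diene is funnelled into 11.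

Step 9
Reactants: 11 (1S,4S,6R)-4,8-dibromo-3,7,7-trimethyl-1-{[tri(propan-2-yl)silyl]oxy}spiro[5.5]undeca-2,8-dien-11-one
Product: 12 (1S,3S,4S,6R)-4,8-dibromo-3-chloro-3,7,7-trimethyl-1-{[tri(propan-2-yl)silyl]oxy}spiro[5.5]undec-8-en-11-one
Conditions: HCl (g), CH2Cl2, −78 → −20 °C
Reagents that add atoms: hydrogen chloride Cl
Why: Markovnikov ionic hydrochlorination with neighbouring-group participation: protonation at C2 gives the tertiary C3 cation, the C4 bromine bridges it on the face fixed in step 8, and chloride opens the unsymmetrical bromonium ion at the tertiary carbon anti to bromine, so the 3S centre (Cl trans to Br) is set by stereochemical relay and not by facial bias.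

Step 10
Reactants: 12 (1S,3S,4S,6R)-4,8-dibromo-3-chloro-3,7,7-trimethyl-1-{[tri(propan-2-yl)silyl]oxy}spiro[5.5]undec-8-en-11-one
Product: 13 (1S,3S,4S,6R)-4,8-dibromo-3-chloro-3,7,7,11-tetramethyl-1-{[tri(propan-2-yl)silyl]oxy}spiro[5.5]undec-8-en-11-ol (C11 configuration not assigned)
Conditions: MeLi, CeCl3, THF, −78 °C
Reagents that add atoms: methyllithium [Li]C
Why: The weakly basic, oxophilic organocerium reagent should add to the hindered, enolisable ketone at a temperature at which the alkyl and vinyl halides do not react; the new C11 centre need not be controlled because step 11 removes it.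

Step 11
Reactants: 13 (1S,3S,4S,6R)-4,8-dibromo-3-chloro-3,7,7,11-tetramethyl-1-{[tri(propan-2-yl)silyl]oxy}spiro[5.5]undec-8-en-11-ol
Product: 14 (1S,3S,4S,6R)-4,8-dibromo-3-chloro-3,7,7,11-tetramethyl-1-{[tri(propan-2-yl)silyl]oxy}spiro[5.5]undeca-8,10-diene
Conditions: Burgess reagent, toluene, 60 °C
Reagents that add atoms: none
Why: Burgess dehydration (syn elimination through the sulfamate ester) should take the C10 hydrogen, which is allylic to the C8=C9 bromoalkene, and so give the conjugated 8,10-diene in preference to the exocyclic alkene.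

Step 12
Reactants: 14 (1S,3S,4S,6R)-4,8-dibromo-3-chloro-3,7,7,11-tetramethyl-1-{[tri(propan-2-yl)silyl]oxy}spiro[5.5]undeca-8,10-diene
Product: 15 (1S,3S,4S,6R)-4,8-dibromo-3-chloro-3,7,7,11-tetramethylspiro[5.5]undeca-8,10-dien-1-ol
Conditions: HF·pyridine, pyridine, THF, 0 °C → rt
Reagents that add atoms: none
Why: Fluoride-driven Si–O cleavage under buffered, weakly acidic conditions that should not eliminate the vicinal bromochloride or protonate the bromodiene.

Step 13
Reactants: 15 (1S,3S,4S,6R)-4,8-dibromo-3-chloro-3,7,7,11-tetramethylspiro[5.5]undeca-8,10-dien-1-ol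
Product: 16 prepacifenol, (1S,3S,4S,6R,10R,11S)-4,8-dibromo-3-chloro-10,11-epoxy-3,7,7,11-tetramethylspiro[5.5]undec-8-en-1-ol
Conditions: VO(acac)2 (cat.), t-BuOOH, CH2Cl2, 0 °C; non-acidic work-up, used without chromatography on silica
Reagents that add atoms: tert-butyl hydroperoxide CC(C)(C)OO
Why: Vanadium-catalysed hydroxyl-directed epoxidation: the homoallylic C1 alkoxide delivers oxygen to the proximal, electron-richer C10=C11 bond on the face of ring B where C1 sits (10R,11S), while the deactivated bromoalkene is left alone.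

Step 14
Reactants: 16 prepacifenol
Product: 17 prepacifenol epoxide, (1S,3S,4S,6R,8R,9R,10R,11S)-4,8-dibromo-3-chloro-8,9:10,11-diepoxy-3,7,7,11-tetramethylspiro[5.5]undecan-1-ol
Conditions: dimethyldioxirane, acetone, 0 °C
Reagents that add atoms: dimethyldioxirane CC1(C)OO1
Why: Neutral dioxirane epoxidation of the vinyl bromide from the face anti to the adjacent 10,11-epoxide (the C5 face of ring B) should give the trans-diepoxide with 8R,9R configuration, without acid that could open the vinyl epoxide or the bromo-epoxide.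

Compound list
1 | 2,2-dimethylcyclohexane-1,3-dione | CC1(C)C(=O)CCCC1=O | starting material
2 | 3-bromo-2,2-dimethylcyclohex-3-en-1-one | CC1(C)C(=O)CCC=C1Br | intermediate
3 | 1-bromo-6,6-dimethyl-5-methylidenecyclohex-1-ene | C=C1CCC=C(Br)C1(C)C | intermediate
4 | rac-4-bromo-5,5-dimethyl-6-methylidenecyclohex-3-en-1-ol | C=C1C(O)CC=C(Br)C1(C)C | intermediate
5 | 4-bromo-5,5-dimethyl-6-methylidenecyclohex-3-en-1-one | C=C1C(=O)CC=C(Br)C1(C)C | intermediate
6 | but-3-yn-1-ol | C#CCCO | starting material
7 | [(1E)-4-(dimethylalumanyloxy)-2-methylbut-1-en-1-yl]dimethylalumane (alkenylalane, formed in the flask) | C[Al](C)/C=C(\C)CCO[Al](C)C | intermediate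
8 | (3E)-4-bromo-3-methylbut-3-en-1-ol | OCC/C(C)=C/Br | intermediate
9 | (3E)-4-bromo-3-methylbut-3-enal | O=CC/C(C)=C/Br | intermediate
10 | {[(1E,3E)-4-bromo-3-methylbuta-1,3-dien-1-yl]oxy}tri(propan-2-yl)silane | CC(C)[Si](C(C)C)(C(C)C)O/C=C/C(C)=C/Br | intermediate
11 | (1S,4S,6R)-4,8-dibromo-3,7,7-trimethyl-1-{[tri(propan-2-yl)silyl]oxy}spiro[5.5]undeca-2,8-dien-11-one (C1–O and C4–Br cis to each other and to C7) | CC1(C)[C@@]2(C[C@H](Br)C(C)=C[C@@H]2O[Si](C(C)C)(C(C)C)C(C)C)C(=O)CC=C1Br | intermediate
12 | (1S,3S,4S,6R)-4,8-dibromo-3-chloro-3,7,7-trimethyl-1-{[tri(propan-2-yl)silyl]oxy}spiro[5.5]undec-8-en-11-one | CC1(C)[C@@]2(C[C@H](Br)[C@@](C)(Cl)C[C@@H]2O[Si](C(C)C)(C(C)C)C(C)C)C(=O)CC=C1Br | intermediate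
13 | (1S,3S,4S,6R)-4,8-dibromo-3-chloro-3,7,7,11-tetramethyl-1-{[tri(propan-2-yl)silyl]oxy}spiro[5.5]undec-8-en-11-ol (C11 not assigned) | CC1(C)[C@@]2(C[C@H](Br)[C@@](C)(Cl)C[C@@H]2O[Si](C(C)C)(C(C)C)C(C)C)C(C)(O)CC=C1Br | intermediate
14 | (1S,3S,4S,6R)-4,8-dibromo-3-chloro-3,7,7,11-tetramethyl-1-{[tri(propan-2-yl)silyl]oxy}spiro[5.5]undeca-8,10-diene | CC1(C)[C@@]2(C[C@H](Br)[C@@](C)(Cl)C[C@@H]2O[Si](C(C)C)(C(C)C)C(C)C)C(C)=CC=C1Br | intermediate
15 | (1S,3S,4S,6R)-4,8-dibromo-3-chloro-3,7,7,11-tetramethylspiro[5.5]undeca-8,10-dien-1-ol | CC1(C)[C@@]2(C[C@H](Br)[C@@](C)(Cl)C[C@@H]2O)C(C)=CC=C1Br | intermediate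
16 | prepacifenol, (1S,3S,4S,6R,10R,11S)-4,8-dibromo-3-chloro-10,11-epoxy-3,7,7,11-tetramethylspiro[5.5]undec-8-en-1-ol | CC1(C)[C@@]2(C[C@H](Br)[C@@](C)(Cl)C[C@@H]2O)[C@]2(C)O[C@@H]2C=C1Br | intermediate
17 | prepacifenol epoxide, (1S,3S,4S,6R,8R,9R,10R,11S)-4,8-dibromo-3-chloro-8,9:10,11-diepoxy-3,7,7,11-tetramethylspiro[5.5]undecan-1-ol | CC1(C)[C@@]2(C[C@H](Br)[C@@](C)(Cl)C[C@@H]2O)[C@]2(C)O[C@@H]2[C@H]2O[C@]21Br | target

Total step count: 14. Longest linear sequence: 11 steps (steps 1–4, then 8–14).

Steps most likely to fail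

Step 8. The cycloaddition may lose exo topology or enantioface control at the doubly hindered dienophile, or may stall after the first C–C bond through silyl transfer (Mukaiyama–Michael arrest). The fallback replaces catalyst control by a covalently bound auxiliary on a diene that cannot transfer silicon. It sets out from 9 (with 5) and comes back at 12. The potassium dienolate of 9 (KN(SiMe3)2, THF, −78 °C) is acylated with O-methylmandeloyl chloride (of the handedness that delivers the 6R adduct) to give (1E,3E)-4-bromo-3-methylbuta-1,3-dien-1-yl 2-methoxy-2-phenylacetate F1. Cycloaddition of F1 with 5 under BF3·OEt2 in toluene at −40 °C, with the facial bias coming from the mandelate, should give (1S,4S,6R)-4,8-dibromo-3,7,7-trimethyl-11-oxospiro[5.5]undeca-2,8-dien-1-yl 2-methoxy-2-phenylacetate F2. Hydrochlorination as in step 9, to which the ester is more robust than the silyl ether, gives (1S,3S,4S,6R)-4,8-dibromo-3-chloro-3,7,7-trimethyl-11-oxospiro[5.5]undec-8-en-1-yl 2-methoxy-2-phenylacetate F3. Brief methanolysis (K2CO3, MeOH, 0 °C) releases (1S,3S,4S,6R)-4,8-dibromo-3-chloro-1-hydroxy-3,7,7-trimethylspiro[5.5]undec-8-en-11-one F4, which is silylated at once (TIPSOTf, 2,6-lutidine, CH2Cl2, −78 °C) to 12.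

Step 9. Ionisation of the allylic C–Br or C–O bond (allylic transposition, loss of the silyl ether) may outrun protonation of the inductively deactivated alkene. The fallback moves the double bond first and then adds BrCl. It sets out from 10 (with 5) and comes back at 12. Bromine–lithium exchange on 10 (t-BuLi, Et2O, −78 °C) and quenching with Me3SiCl give {[(1E,3E)-3-methyl-4-(trimethylsilyl)buta-1,3-dien-1-yl]oxy}tri(propan-2-yl)silane F5. Its cycloaddition with 5 under the conditions of step 8 should give the allylsilane (1S,4S,6R)-8-bromo-3,7,7-trimethyl-1-{[tri(propan-2-yl)silyl]oxy}-4-(trimethylsilyl)spiro[5.5]undeca-2,8-dien-11-one F6. Protodesilylation (CF3CO2H, CH2Cl2, −20 °C; proton to C2, double bond to C3=C4) gives (1S,6R)-8-bromo-3,7,7-trimethyl-1-{[tri(propan-2-yl)silyl]oxy}spiro[5.5]undeca-3,8-dien-11-one F7. Markovnikov anti bromochlorination with Bu4NBrCl2 in CH2Cl2 at −78 °C would then lead to 12. In this variant the face of bromonium formation is under substrate control, and may well favour the other face, so it has to be checked.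

Step 10. Enolisation of the hindered β,γ-unsaturated ketone toward C10, or halogen–metal exchange and elimination at the vicinal bromochloride, may compete with 1,2-addition. The fallback turns the enolisation into the productive path. It sets out from 12 and comes back at 14, bypassing 13 and step 11. Deprotonation with KN(SiMe3)2 and O-triflation with PhNTf2 (THF, −78 °C) give the bromodienyl triflate (1S,3S,4S,6R)-4,8-dibromo-3-chloro-3,7,7-trimethyl-1-{[tri(propan-2-yl)silyl]oxy}spiro[5.5]undeca-8,10-dien-11-yl trifluoromethanesulfonate F8. Coupling with Me2CuLi (THF, −20 °C) is expected to proceed at the triflate faster than at the hindered vinyl bromide and to give 14.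

Further compounds
F1 | step 8 | (1E,3E)-4-bromo-3-methylbuta-1,3-dien-1-yl 2-methoxy-2-phenylacetate (one enantiomer; mandelate drawn without its configuration in F1–F3) | COC(C(=O)O/C=C/C(C)=C/Br)c1ccccc1
F2 | step 8 | (1S,4S,6R)-4,8-dibromo-3,7,7-trimethyl-11-oxospiro[5.5]undeca-2,8-dien-1-yl 2-methoxy-2-phenylacetate | CC1(C)[C@@]2(C[C@H](Br)C(C)=C[C@@H]2OC(=O)C(OC)c3ccccc3)C(=O)CC=C1Br
F3 | step 8 | (1S,3S,4S,6R)-4,8-dibromo-3-chloro-3,7,7-trimethyl-11-oxospiro[5.5]undec-8-en-1-yl 2-methoxy-2-phenylacetate | CC1(C)[C@@]2(C[C@H](Br)[C@@](C)(Cl)C[C@@H]2OC(=O)C(OC)c3ccccc3)C(=O)CC=C1Br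
F4 | step 8 | (1S,3S,4S,6R)-4,8-dibromo-3-chloro-1-hydroxy-3,7,7-trimethylspiro[5.5]undec-8-en-11-one | CC1(C)[C@@]2(C[C@H](Br)[C@@](C)(Cl)C[C@@H]2O)C(=O)CC=C1Br
F5 | step 9 | {[(1E,3E)-3-methyl-4-(trimethylsilyl)buta-1,3-dien-1-yl]oxy}tri(propan-2-yl)silane | CC(C)[Si](C(C)C)(C(C)C)O/C=C/C(C)=C/[Si](C)(C)C
F6 | step 9 | (1S,4S,6R)-8-bromo-3,7,7-trimethyl-1-{[tri(propan-2-yl)silyl]oxy}-4-(trimethylsilyl)spiro[5.5]undeca-2,8-dien-11-one | CC1(C)[C@@]2(C[C@H]([Si](C)(C)C)C(C)=C[C@@H]2O[Si](C(C)C)(C(C)C)C(C)C)C(=O)CC=C1Br
F7 | step 9 | (1S,6R)-8-bromo-3,7,7-trimethyl-1-{[tri(propan-2-yl)silyl]oxy}spiro[5.5]undeca-3,8-dien-11-one | CC1(C)[C@@]2(CC=C(C)C[C@@H]2O[Si](C(C)C)(C(C)C)C(C)C)C(=O)CC=C1Br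
F8 | step 10 | (1S,3S,4S,6R)-4,8-dibromo-3-chloro-3,7,7-trimethyl-1-{[tri(propan-2-yl)silyl]oxy}spiro[5.5]undeca-8,10-dien-11-yl trifluoromethanesulfonate | CC1(C)[C@@]2(C[C@H](Br)[C@@](C)(Cl)C[C@@H]2O[Si](C(C)C)(C(C)C)C(C)C)C(OS(=O)(=O)C(F)(F)F)=CC=C1Br
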